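The plan cuts the pyran ring of the chromene at O1–C8a. C8a sits para to C6, whose acetyl group is carried as a nitrile, so it accepts an oxygen nucleophile, and O1 and the ester oxygen are held by adjacent carbons (C2 and its CH2 group). An aryl shift from the primary to the tertiary oxygen therefore turns a seven-membered benzoxepinol into the six-membered ring, with the fully substituted C2 already in place and untouched. The substrate for this step is (3R)-3-hydroxy-9-methoxy-3-methyl-2,3-dihydro-1-benzoxepine-7-carbonitrile, built from a chiral glycidyl aryl ether by one-carbon homologation and ring-closing metathesis. Grignard addition to the nitrile and feruloylation complete the route.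

Key step: step 5

Remark: 3-bromo-4-hydroxy-5-methoxybenzonitrile (5-bromovanillonitrile) is assumed to be a catalogue compound.
Remark: the phenol oxygen is joined to the hydroxymethyl carbon of the glycidol and the epoxide CH2 ends as the vinyl CH, so the (S) enantiomer of 2-methylglycidol is required; opening the epoxide with the phenoxide instead would require the (R) enantiomer.
Remark: compound 7 carries benzoxepine numbers (O1, C2, C3, C4=C5, C5a to C9a) and compounds from 9 on carry chromene numbers; C9a of 7 becomes C8a of 9 and C3 of 7 becomes C2 of 9.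

Step 1
Reactants: 1 3-bromo-4-hydroxy-5-methoxybenzonitrile
Product: 2 3-ethenyl-4-hydroxy-5-methoxybenzonitrile
Conditions: vinylboronic acid pinacol ester (1.5 equiv), PdCl2(dppf) (3 mol %), K2CO3 (3 equiv), 1,4-dioxane/H2O (4:1), 85 °C
Reagents that add atoms: 2-ethenyl-4,4,5,5-tetramethyl-1,3,2-dioxaborolane, C=CB1OC(C)(C)C(C)(C)O1
Why: Suzuki–Miyaura vinylation of the aryl bromide, which tolerates the free phenol (present as phenoxide in aqueous carbonate) and the nitrile; no stereocentre is involved.

Step 2
Reactants: 2 3-ethenyl-4-hydroxy-5-methoxybenzonitrile; 3 (S)-2-methylglycidol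
Product: 4 3-ethenyl-5-methoxy-4-{[(2R)-2-methyloxiran-2-yl]methoxy}benzonitrile
Conditions: PPh3 (1.3 equiv), DIAD (1.3 equiv), THF, 0 °C → rt
Reagents that add atoms: none
Why: Mitsunobu etherification, in which the acidic, hindered phenol displaces the oxyphosphonium group at the primary carbon of 3 without touching the epoxide or its quaternary carbon, so the configuration of 3 is carried over unchanged (the descriptor changes from S to R only through the CIP ranking of the two CH2 groups).

Step 3
Reactants: 4 3-ethenyl-5-methoxy-4-{[(2R)-2-methyloxiran-2-yl]methoxy}benzonitrile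
Product: 6 3-ethenyl-4-{[(2R)-2-hydroxy-2-methylbut-3-en-1-yl]oxy}-5-methoxybenzonitrile, via oxidosulfonium betaine 5 (not isolated)
Conditions: Me3S+ I− (3.3 equiv), n-BuLi (3.1 equiv), THF, −10 °C; then 4, −10 → 10 °C; sat. aq. NH4Cl
Reagents that add atoms: trimethylsulfonium iodide, C[S+](C)C.[I-]
Why: Sulfonium-ylide homologation of a terminal epoxide to an allylic alcohol, in which the ylide opens the epoxide at its CH2 to betaine 5 and a further equivalent turns the sulfonium into an ylide that removes the β-hydrogen intramolecularly with loss of dimethyl sulfide, leaving the quaternary centre untouched; the donor-substituted nitrile should not compete for this stabilised carbon nucleophile at low temperature, and n-BuLi is kept below the sulfonium salt so that no alkyllithium reaches the nitrile.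

Step 4
Reactants: 6 3-ethenyl-4-{[(2R)-2-hydroxy-2-methylbut-3-en-1-yl]oxy}-5-methoxybenzonitrile
Product: 7 (3R)-3-hydroxy-9-methoxy-3-methyl-2,3-dihydro-1-benzoxepine-7-carbonitrile
Conditions: second-generation Grubbs catalyst (5 mol %), CH2Cl2 (0.005 M), 40 °C
Reagents that add atoms: none
Why: Ring-closing metathesis between the styrene and the vinyl carbinol closes the seven-membered ring, in which the new C4=C5 bond can only be cis; free tertiary allylic alcohols and aryl nitriles are tolerated by the ruthenium carbene, and high dilution suppresses dimerisation.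

Step 5
Reactants: 7 (3R)-3-hydroxy-9-methoxy-3-methyl-2,3-dihydro-1-benzoxepine-7-carbonitrile
Product: 9 (2R)-2-(hydroxymethyl)-8-methoxy-2-methyl-2H-chromene-6-carbonitrile, via bridged Meisenheimer ketal 8 (not isolated)
Conditions: KH (1.2 equiv), 18-crown-6 (1.2 equiv), THF, 0 → 45 °C; then sat. aq. NH4Cl
Reagents that add atoms: none
Why: Proposed new method: KH gives the tertiary potassium alkoxide, which in the ring conformer with pseudo-axial oxygen lies over C9a and adds there ipso, giving cyclohexadienide 8, whose charge is taken up by the para nitrile and whose ketal carbon is part of a 6,8-dioxabicyclo[3.2.1]oct-2-ene, the strain-tolerant skeleton of the 1,6-anhydrohexoses; 8 then breaks its C9a–O1 bond and releases the primary alkoxide of 9. The closest known reaction type is the O-to-O Smiles rearrangement of 2-aryloxyethanols through spiro Meisenheimer ketals of activated arenes; the new element is the transannular, bridged variant that contracts a ring. The pyran ring closes by transannular ipso attack of oxygen on an sp2 ring carbon (a 5-exo-trig addition as seen from the dioxolane ring of 8) and becomes a free six-membered ring when the oxepine C–O bond opens. No stereocentre is formed: the ketal carbon of 8 is fixed by the bridge and disappears again, and C3 of 7 becomes C2 of 9 with all four of its bonds intact, so (R) is retained. The step needs the aryl group to end on the tertiary oxygen, which is secured by expulsion of the less basic primary alkoxide, by the change from a seven- to a six-membered ring and by the non-enolisable nitrile that keeps the ring electrophilic in base; the substrate has no hydrogen through which the alkoxide could isomerise the C4=C5 bond.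

Step 6
Reactants: 9 (2R)-2-(hydroxymethyl)-8-methoxy-2-methyl-2H-chromene-6-carbonitrile
Product: 11 1-[(2R)-2-(hydroxymethyl)-8-methoxy-2-methyl-2H-chromen-6-yl]ethan-1-one, via ketimine 10 (not isolated)
Conditions: MeMgBr (4 equiv), THF/toluene (1:2), 0 → 65 °C; then 10% aq. citric acid, rt
Reagents that add atoms: methylmagnesium bromide, C[Mg]Br; water, O
Why: Grignard addition to the nitrile, after the primary alcohol has been masked in situ as its magnesium alkoxide, gives the N-magnesio ketimine (10 after protonation), which cannot take up a second methyl group and is hydrolysed by mild aqueous acid to the methyl ketone without affecting the quaternary C2.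

Step 7
Reactants: 12 ferulic acid
Product: 14 (2E)-3-{4-[(tert-butyldimethylsilyl)oxy]-3-methoxyphenyl}prop-2-enoic acid, via bis-silyl ferulate 13 (not isolated)
Conditions: TBSCl (2.3 equiv), imidazole (5 equiv), DMF, rt; then AcOH/THF/H2O (3:1:1), rt
Reagents that add atoms: tert-butyldimethylsilyl chloride, CC(C)(C)[Si](C)(C)Cl
Why: Silylation of both acidic oxygens followed by selective hydrolysis of the labile silyl ester, which leaves the aryl silyl ether, is the standard way to mask the phenol of a hydroxycinnamic acid before carboxyl activation.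

Step 8
Reactants: 11 1-[(2R)-2-(hydroxymethyl)-8-methoxy-2-methyl-2H-chromen-6-yl]ethan-1-one; 14 (2E)-3-{4-[(tert-butyldimethylsilyl)oxy]-3-methoxyphenyl}prop-2-enoic acid
Product: 15 [(2R)-6-acetyl-8-methoxy-2-methyl-2H-chromen-2-yl]methyl (2E)-3-{4-[(tert-butyldimethylsilyl)oxy]-3-methoxyphenyl}prop-2-enoate
Conditions: EDC·HCl (1.5 equiv), DMAP (0.3 equiv), CH2Cl2, 0 °C → rt
Reagents that add atoms: none
Why: Steglich esterification (carbodiimide activation with DMAP acyl transfer) acylates the neopentyl-type primary alcohol at oxygen with no substitution at carbon, the silyl ether prevents self-acylation of the phenol, and the (E)-alkene and C2 are unchanged.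

Step 9
Reactants: 15 [(2R)-6-acetyl-8-methoxy-2-methyl-2H-chromen-2-yl]methyl (2E)-3-{4-[(tert-butyldimethylsilyl)oxy]-3-methoxyphenyl}prop-2-enoate
Product: 16 [(2R)-6-acetyl-8-methoxy-2-methyl-2H-chromen-2-yl]methyl (2E)-3-(4-hydroxy-3-methoxyphenyl)prop-2-enoate
Conditions: TBAF (1.1 equiv), AcOH (1.2 equiv), THF, 0 °C
Reagents that add atoms: none
Why: Fluoride-mediated desilylation cleaves the aryl silyl ether rapidly, and buffering with acetic acid keeps the liberated phenoxide from attacking the cinnamate ester or the ketone.

Compound list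
1 | 3-bromo-4-hydroxy-5-methoxybenzonitrile | N#Cc1cc(Br)c(O)c(OC)c1 | starting material
2 | 3-ethenyl-4-hydroxy-5-methoxybenzonitrile | N#Cc1cc(C=C)c(O)c(OC)c1 | intermediate
3 | (S)-2-methylglycidol, [(2S)-2-methyloxiran-2-yl]methanol | OC[C@@]1(C)CO1 | starting material
4 | 3-ethenyl-5-methoxy-4-{[(2R)-2-methyloxiran-2-yl]methoxy}benzonitrile | N#Cc1cc(C=C)c(OC[C@@]2(C)CO2)c(OC)c1 | intermediate
5 | [(3R)-4-(4-cyano-2-ethenyl-6-methoxyphenoxy)-3-methyl-3-oxidobutyl]dimethylsulfonium (betaine) | C[S+](C)CC[C@@](C)([O-])COc1c(C=C)cc(C#N)cc1OC | intermediate (not isolated)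
6 | 3-ethenyl-4-{[(2R)-2-hydroxy-2-methylbut-3-en-1-yl]oxy}-5-methoxybenzonitrile | C=C[C@@](C)(O)COc1c(C=C)cc(C#N)cc1OC | intermediate
7 | (3R)-3-hydroxy-9-methoxy-3-methyl-2,3-dihydro-1-benzoxepine-7-carbonitrile | N#Cc1cc2C=C[C@@](C)(O)COc2c(OC)c1 | intermediate
8 | potassium cyclohexadienide in which the former C9a is a ketal carbon bonded to O1 and to the C3 oxygen (6,8-dioxabicyclo[3.2.1]oct-2-ene bridge; configuration of the ketal carbon dictated by the (R) centre) | N#C[C-]1C=C2C=C[C@]3(C)CO[C@]2(O3)C(OC)=C1.[K+] | intermediate (not isolated)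
9 | (2R)-2-(hydroxymethyl)-8-methoxy-2-methyl-2H-chromene-6-carbonitrile | OC[C@@]1(C)C=Cc2cc(C#N)cc(OC)c2O1 | intermediate
10 | [(2R)-6-ethanimidoyl-8-methoxy-2-methyl-2H-chromen-2-yl]methanol (ketimine, present as its bromomagnesium salt until the quench) | OC[C@@]1(C)C=Cc2cc(C(C)=N)cc(OC)c2O1 | intermediate (not isolated)
11 | 1-[(2R)-2-(hydroxymethyl)-8-methoxy-2-methyl-2H-chromen-6-yl]ethan-1-one | OC[C@@]1(C)C=Cc2cc(C(C)=O)cc(OC)c2O1 | intermediate
12 | ferulic acid, (2E)-3-(4-hydroxy-3-methoxyphenyl)prop-2-enoic acid | COc1cc(/C=C/C(=O)O)ccc1O | starting material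
13 | tert-butyldimethylsilyl (2E)-3-{4-[(tert-butyldimethylsilyl)oxy]-3-methoxyphenyl}prop-2-enoate | COc1cc(/C=C/C(=O)O[Si](C)(C)C(C)(C)C)ccc1O[Si](C)(C)C(C)(C)C | intermediate (not isolated)
14 | (2E)-3-{4-[(tert-butyldimethylsilyl)oxy]-3-methoxyphenyl}prop-2-enoic acid | COc1cc(/C=C/C(=O)O)ccc1O[Si](C)(C)C(C)(C)C | intermediate
15 | [(2R)-6-acetyl-8-methoxy-2-methyl-2H-chromen-2-yl]methyl (2E)-3-{4-[(tert-butyldimethylsilyl)oxy]-3-methoxyphenyl}prop-2-enoate | COc1cc(/C=C/C(=O)OC[C@@]2(C)C=Cc3cc(C(C)=O)cc(OC)c3O2)ccc1O[Si](C)(C)C(C)(C)C | intermediate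
16 | [(2R)-6-acetyl-8-methoxy-2-methyl-2H-chromen-2-yl]methyl (2E)-3-(4-hydroxy-3-methoxyphenyl)prop-2-enoate (CNP0168033.1) | COc1cc(/C=C/C(=O)OC[C@@]2(C)C=Cc3cc(C(C)=O)cc(OC)c3O2)ccc1O | target

Total step count: 9. Longest linear sequence: 8 (steps 1 to 6, then 8 and 9); step 7 is a one-step side branch.

Steps most likely to fail

Step 5 (Proposed new method). The ipso addition may not take place, because C9a bears an alkoxy group and is activated only by the para nitrile while the ortho methoxy group donates; under forcing conditions the alkoxide may instead be consumed by addition to the nitrile. The fallback forms the O–C2 bond by palladium-catalysed allylic etherification and then closes the pyran ring by metathesis, both known reaction types. It sets out from phenol 2, which is treated with racemic 2-methyl-2-vinyloxirane (CC1(C=C)CO1), Pd2(dba)3·CHCl3 and the C2-symmetric trans-1,2-diaminocyclohexane bis(2-diphenylphosphinobenzamide) ligand in CH2Cl2 at rt. This is an asymmetric allylic etherification with dynamic kinetic asymmetric transformation of the vinyl epoxide, the phenol being delivered to the tertiary terminus; the ligand antipode is chosen to give the (R) ether, and the sense of induction must be confirmed. The product should be 3-ethenyl-4-{[(2R)-1-hydroxy-2-methylbut-3-en-2-yl]oxy}-5-methoxybenzonitrile F1. Ring-closing metathesis of F1 with second-generation Grubbs catalyst in CH2Cl2 at 40 °C comes back to the route at 9.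

Step 3. Excess ylide may add to the nitrile, or opening of the hindered epoxide CH2 may stall before the elimination. The fallback replaces the ylide homologation by oxidation and olefination, and needs the other glycidol enantiomer because the phenoxide now attacks the epoxide CH2. It sets out from 2, which is heated with (R)-2-methylglycidol (OC[C@]1(C)CO1) and catalytic Cs2CO3 in DMF at 90 °C to give 4-{[(2R)-2,3-dihydroxy-2-methylpropyl]oxy}-3-ethenyl-5-methoxybenzonitrile F2. Swern oxidation of the primary alcohol gives 3-ethenyl-4-{[(2S)-2-hydroxy-2-methyl-3-oxopropyl]oxy}-5-methoxybenzonitrile F3, which has no α-hydrogen and so cannot epimerise. Wittig methylenation (Ph3P=CH2, THF, −78 → 0 °C) comes back at 6.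

Step 6. Addition to the donor-deactivated nitrile may stall once the magnesium alkoxide has precipitated, or the acidic hydrolysis of the ketimine may damage the acid-sensitive chromene. The fallback goes through the aldehyde oxidation level. From 9, i-Bu2AlH (CH2Cl2, −78 °C; aqueous tartrate work-up) gives (2R)-2-(hydroxymethyl)-8-methoxy-2-methyl-2H-chromene-6-carbaldehyde F4. MeMgBr (THF, 0 °C) gives 1-[(2R)-2-(hydroxymethyl)-8-methoxy-2-methyl-2H-chromen-6-yl]ethan-1-ol F5 as both carbinol epimers. MnO2 (CH2Cl2, rt) oxidises only the benzylic alcohol and comes back at 11.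

Further compounds
F1 | step 5 | 3-ethenyl-4-{[(2R)-1-hydroxy-2-methylbut-3-en-2-yl]oxy}-5-methoxybenzonitrile | OC[C@@](C)(C=C)Oc1c(C=C)cc(C#N)cc1OC
F2 | step 3 | 4-{[(2R)-2,3-dihydroxy-2-methylpropyl]oxy}-3-ethenyl-5-methoxybenzonitrile | OC[C@@](C)(O)COc1c(C=C)cc(C#N)cc1OC
F3 | step 3 | 3-ethenyl-4-{[(2S)-2-hydroxy-2-methyl-3-oxopropyl]oxy}-5-methoxybenzonitrile | O=C[C@@](C)(O)COc1c(C=C)cc(C#N)cc1OC
F4 | step 6 | (2R)-2-(hydroxymethyl)-8-methoxy-2-methyl-2H-chromene-6-carbaldehyde | OC[C@@]1(C)C=Cc2cc(C=O)cc(OC)c2O1
F5 | step 6 | 1-[(2R)-2-(hydroxymethyl)-8-methoxy-2-methyl-2H-chromen-6-yl]ethan-1-ol | OC[C@@]1(C)C=Cc2cc(C(C)O)cc(OC)c2O1
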